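**Retrosynthetic overview**
- Last C–C bond: CH2–phenyl, made by displacing the primary triflate of the 5-(hydroxymethyl)lactone with a phenyl cuprate.
- γ-Lactone ring: the only ring built (both arenes and the bicyclic acetal are bought). It comes from Baeyer–Villiger cleavage of α-veratroyloxy-Cyrene, and the acetal carbon leaves as formate.
- Key bond C3–O(veratroyl): [3,3]-sigmatropic shift of the N-vinyl-O-veratroylhydroxylamine made from the N-methyl nitrone of Cyrene and veratroyl chloride.
- Stereochemistry: lactone C5 is the bought C1 stereocentre of Cyrene. Lactone C3 is set in the [3,3] step on the face away from the anhydro bridge, which gives the trans lactone.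
- Order: bought bicyclic ketone → C3–O bond → lactone ring → benzyl group.

Assumption: the SMILES is read as the (3R,5R) trans-lactone, and Cyrene is bought as the single (1S,5R) enantiomer in which it is sold.

**Step 1**
Reactants: 1 Cyrene, (1S,5R)-6,8-dioxabicyclo[3.2.1]octan-4-one; 2 N-methylhydroxylamine hydrochloride
Product: 3 (1S,5R)-N-methyl-6,8-dioxabicyclo[3.2.1]octan-4-imine N-oxide (ketonitrone; C=N geometry irrelevant)
Conditions: NaOAc, 4 Å MS, EtOH, rt to 40 °C; filter, evaporate, use crude
Reagents that add atoms: N-methylhydroxylamine hydrochloride (2), CNO.Cl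
Why: Nitrone formation by condensation works because this ketone is electrophilic enough to hydrate readily, no stereocentre is touched, and only C3 can later lose a proton because C5 is a bridgehead acetal carbon.

**Step 2**
Reactants: 3 ketonitrone; 4 3,4-dimethoxybenzoyl chloride (veratroyl chloride)
Product: 7 (1S,3R,5R)-4-oxo-6,8-dioxabicyclo[3.2.1]octan-3-yl 3,4-dimethoxybenzoate, via N-vinyl-O-acylhydroxylamine 5 (not isolated), via acyloxy imine 6 (not isolated)
Conditions: 4 (1.1 equiv), Et3N (1.2 equiv), CH2Cl2, −20 °C to rt; then THF/aq. citric acid, rt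
Reagents that add atoms: 3,4-dimethoxybenzoyl chloride (4), COc1ccc(C(=O)Cl)cc1OC; water, O
Why: O-acylation of the nitrone and loss of HCl give 5, whose weak N–O bond breaks in a [3,3]-sigmatropic (hetero-Claisen) rearrangement that forms the C3–O bond on the exo face away from the O6–C7 bridge (equatorial, also the thermodynamic epimer), so the bought bicycle sets (3R) before mild acid hydrolysis of imine 6 frees the ketone.

**Step 3**
Reactants: 7 α-veratroyloxy ketone
Product: 10 (3R,5S)-5-(hydroxymethyl)-2-oxooxolan-3-yl 3,4-dimethoxybenzoate, via ring-expanded acyloxy acetal 8 (not isolated), via formate ester 9 (not isolated)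
Conditions: mCPBA, CH2Cl2, 0 °C to rt; then Amberlyst-15, MeOH, 40 °C
Reagents that add atoms: mCPBA, O=C(OO)c1cccc(Cl)c1 (oxygen atom inserted to give 8)
Why: In this Baeyer–Villiger oxidation the acetal carbon with its two oxygen donors migrates in preference to the acyloxy-bearing C3, after which 8 collapses by transacylation to the γ-lactone formate 9 and acid methanolysis removes only the formate, leaving both stereocentres untouched.

**Step 4**
Reactants: 10 hydroxymethyl lactone
Product: 11 (3R,5S)-2-oxo-5-{[(trifluoromethyl)sulfonyl]oxymethyl}oxolan-3-yl 3,4-dimethoxybenzoate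
Conditions: Tf2O, 2,6-lutidine, CH2Cl2, −40 to −10 °C; cold aqueous wash, short silica plug, use at once
Reagents that add atoms: triflic anhydride, O=S(=O)(OS(=O)(=O)C(F)(F)F)C(F)(F)F
Why: This is O-sulfonylation of the only free hydroxyl, and the hindered weak base neither alkylates on nitrogen nor epimerises the α-acyloxy centre.

**Step 5**
Reactants: 11 primary triflate; 12 phenyllithium
Product: 14 trichoderolide F = (3R,5R)-5-benzyl-2-oxooxolan-3-yl 3,4-dimethoxybenzoate, via lithium diphenylcuprate 13 (not isolated)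
Conditions: 12 (4 equiv), CuI (2 equiv), Et2O, −20 °C; then 11 in THF, −78 to −40 °C; aq. NH4Cl
Reagents that add atoms: phenyllithium (12), [Li]c1ccccc1 (delivered as lithium diphenylcuprate 13)
Why: SN2 coupling of a Gilman cuprate with a primary triflate at −78 °C is far faster than attack on the lactone or aryl ester, the reagent is barely basic so C3 is not epimerised, and C5 changes descriptor from S to R only because the CIP priorities change.

**Compound list**
1 | Cyrene, (1S,5R)-6,8-dioxabicyclo[3.2.1]octan-4-one | O=C1CC[C@H]2CO[C@@H]1O2 | starting material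
2 | N-methylhydroxylamine hydrochloride | CNO.Cl | starting material
3 | (1S,5R)-N-methyl-6,8-dioxabicyclo[3.2.1]octan-4-imine N-oxide | C[N+]([O-])=C1CC[C@H]2CO[C@@H]1O2 | intermediate
4 | 3,4-dimethoxybenzoyl chloride | COc1ccc(C(=O)Cl)cc1OC | starting material
5 | N-methyl-N-[(1S,5R)-6,8-dioxabicyclo[3.2.1]oct-3-en-4-yl]-O-(3,4-dimethoxybenzoyl)hydroxylamine | CN(OC(=O)c3ccc(OC)c(OC)c3)C1=CC[C@H]2CO[C@@H]1O2 | intermediate (not isolated)
6 | (1S,3R,5R)-4-(methylimino)-6,8-dioxabicyclo[3.2.1]octan-3-yl 3,4-dimethoxybenzoate | CN=C1[C@H](OC(=O)c3ccc(OC)c(OC)c3)C[C@H]2CO[C@@H]1O2 | intermediate (not isolated)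
7 | (1S,3R,5R)-4-oxo-6,8-dioxabicyclo[3.2.1]octan-3-yl 3,4-dimethoxybenzoate | O=C1[C@H](OC(=O)c3ccc(OC)c(OC)c3)C[C@H]2CO[C@@H]1O2 | intermediate
8 | (1R,4R,6S)-3-oxo-2,8,9-trioxabicyclo[4.2.1]nonan-4-yl 3,4-dimethoxybenzoate | O=C1O[C@@H]2OC[C@H](C[C@H]1OC(=O)c3ccc(OC)c(OC)c3)O2 | intermediate (not isolated)
9 | (3R,5S)-5-(formyloxymethyl)-2-oxooxolan-3-yl 3,4-dimethoxybenzoate | COc1ccc(C(=O)O[C@@H]2C[C@@H](COC=O)OC2=O)cc1OC | intermediate (not isolated)
10 | (3R,5S)-5-(hydroxymethyl)-2-oxooxolan-3-yl 3,4-dimethoxybenzoate | COc1ccc(C(=O)O[C@@H]2C[C@@H](CO)OC2=O)cc1OC | intermediate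
11 | (3R,5S)-2-oxo-5-{[(trifluoromethyl)sulfonyl]oxymethyl}oxolan-3-yl 3,4-dimethoxybenzoate | COc1ccc(C(=O)O[C@@H]2C[C@@H](COS(=O)(=O)C(F)(F)F)OC2=O)cc1OC | intermediate
12 | phenyllithium | [Li]c1ccccc1 | starting material
13 | lithium diphenylcuprate | [Li+].c1ccc([Cu-]c2ccccc2)cc1 | intermediate (not isolated)
14 | trichoderolide F, (3R,5R)-5-benzyl-2-oxooxolan-3-yl 3,4-dimethoxybenzoate | COc1ccc(C(=O)O[C@@H]2C[C@@H](Cc3ccccc3)OC2=O)cc1OC | target

**Total step count:** 5. **Longest linear sequence:** 5 (1 → 3 → 7 → 10 → 11 → 14).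

**Steps most likely to fail**

Step 1. Ketonitrone formation is an equilibrium and 3 is sensitive to water. The fallback sets out from 1 and comes back at 3, building the N-methyl group by alkylation instead of condensation.
- Compound 1 is converted with NH2OH·HCl and NaOAc in EtOH into Cyrene oxime F1.
- Me3SiCl and Et3N give the O-trimethylsilyl oxime F2.
- MeOTf in CH2Cl2 methylates nitrogen to give the N-methyl-N-(trimethylsilyloxy)iminium triflate F3.
- CsF in MeCN removes silicon under anhydrous conditions and releases 3.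

Step 2. Acylation of the hindered nitrone may lead to hydrolysis or amide-type by-products before the rearrangement occurs. The fallback sets out from 1 (using 4 for the reagent) and comes back at 7, bypassing 3. The N–O–acyl unit is assembled first and meets the ketone under acid.
- Commercial tert-butyl hydroxy(methyl)carbamate is O-acylated with 4 (Et3N, DMAP, CH2Cl2) to give tert-butyl (3,4-dimethoxybenzoyloxy)(methyl)carbamate F4.
- HCl in dioxane gives N-methyl-O-(3,4-dimethoxybenzoyl)hydroxylamine hydrochloride F5.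
- F5 is stirred with 1 in DMSO at rt to 40 °C. Iminium formation and tautomerisation give 5, the same [3,3] shift gives 6, and adventitious water hydrolyses it in the flask to 7.

Step 5. The cuprate may add to the lactone or cleave the α-acyloxy group, and 11 is thermally labile. The fallback sets out from 10 and comes back at 14, replacing the carbanion chemistry with a neutral radical coupling.
- An Appel reaction (CBr4, PPh3, CH2Cl2, 0 °C) gives (3R,5S)-5-(bromomethyl)-2-oxooxolan-3-yl 3,4-dimethoxybenzoate F6.
- F6 is coupled with bromobenzene under silyl-radical nickel/photoredox cross-electrophile conditions: NiCl2·glyme, 4,4'-di-tert-butyl-2,2'-bipyridine, Ir[dF(CF3)ppy]2(dtbbpy)PF6, (Me3Si)3SiH, Na2CO3, DME, blue LED, rt. These conditions tolerate esters and lactones.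

**Further compounds**
F1 | step 1 | (1S,5R)-6,8-dioxabicyclo[3.2.1]octan-4-one oxime | ON=C1CC[C@H]2CO[C@@H]1O2
F2 | step 1 | (1S,5R)-6,8-dioxabicyclo[3.2.1]octan-4-one O-(trimethylsilyl)oxime | C[Si](C)(C)ON=C1CC[C@H]2CO[C@@H]1O2
F3 | step 1 | N-methyl-N-(trimethylsilyloxy)-(1S,5R)-6,8-dioxabicyclo[3.2.1]octan-4-iminium triflate | C[N+](O[Si](C)(C)C)=C1CC[C@H]2CO[C@@H]1O2.[O-]S(=O)(=O)C(F)(F)F
F4 | step 2 | tert-butyl (3,4-dimethoxybenzoyloxy)(methyl)carbamate | CN(OC(=O)c1ccc(OC)c(OC)c1)C(=O)OC(C)(C)C
F5 | step 2 | N-methyl-O-(3,4-dimethoxybenzoyl)hydroxylamine hydrochloride | CNOC(=O)c1ccc(OC)c(OC)c1.Cl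
F6 | step 5 | (3R,5S)-5-(bromomethyl)-2-oxooxolan-3-yl 3,4-dimethoxybenzoate | COc1ccc(C(=O)O[C@@H]2C[C@@H](CBr)OC2=O)cc1OC
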